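**A direct plan and its weak points**

A direct plan would fix the quaternary carbon first by asymmetric conjugate addition to 3-methylcyclopent-2-enone, trim the cyclopentane to the hydroxy dialdehyde A1, close the seven-membered ring by a double Barbier allylation of A1 with a 2-methylidenepropane-1,3-diyl dihalide to the methylidene triol A2, repair this through the silyloxy enone A3 to the triol A4, and acylate A4 twice.
Its weakest steps would be:
- The ring closure on A1 by two successive allylations: an untested intramolecular Barbier reaction that would have to outrun oligomerisation, would set C1 only through an assumed chelate and would form C5 without control.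
- The repair A2 → A3 → A4 (mono-silylation, oxidation with base-mediated alkene migration, Luche reduction, desilylation): four operations that only move one double bond and remake one carbinol, whose configuration beside the quaternary carbon would rest on an uncertain hydride trajectory, while the γ-deprotonated enone A3 could expel its silyloxy group.
- The run-up to A1 (protodesilylation, ozonolysis, hydrogenolysis, double oxidation), which would only turn a vinyl and a benzyloxymethyl group into two formyl groups.

**Plan of the new route**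

- Locants: seven-membered ring C1(O)–C2H2–C3(CH3)=C4H–C5(O)–C6(CH3)–C10(H); five-membered ring C6–C7–C8–C9(OH)(i-Pr)–C10; β is the face of H10. The hardest feature is the C5 carbinol next to the quaternary C6 with O trans to CH3, inside a trans-fused 5–7 system whose two ring oxygens are cis.
- Cuts: the two ester C–O bonds last; then C1–O (silicon tether from the C5 oxygen onto a C1=C10 alkene); then C5–C6 by a [2,3]-Wittig shift; then the ether ring (metathesis at C3=C4, allylation at C1–C2); then C6=C10 by aldol condensation of an opened terpene.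
- Enabling feature: C1–O and C5–O are cis, 1,4 across the C6–C10 fusion and 1,5 through C2–C3(CH3)=C4, with C5 allylic. One oxygen can therefore bridge C1 and C5 in a 4-methyl-3,6-dihydro-2H-pyran whose C1 carries the cyclopentene C10=C6, and can hand C5 over to C6.
- Ring order: a bought cyclohexene is contracted to the cyclopentene (C9 bought with it), a six-membered ether is built on it, and the seven-membered carbocycle appears last by one-carbon ring expansion of that ether. The five-membered ring still precedes the seven-membered one, as in the direct plan; what differs is how each ring arises.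
- Why the weak steps do not arise: no ring is closed between two carbonyl groups; C5 is formed once, together with C6, in a transition state that leaves no choice; no alkene is moved and no carbinol is oxidised and reduced again; the tertiary alcohol is masked during acylation.

Key step: step 6

Assumption: (S)-(+)-terpinen-4-ol is used as the commercial single enantiomer; any (R)-material would become a separable diastereomer in step 3.

**Route**

Step 1
Reactants: 1 (S)-(+)-terpinen-4-ol
Product: 2 triethyl{[(1S)-4-methyl-1-(propan-2-yl)cyclohex-3-en-1-yl]oxy}silane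
Conditions: Et3SiOTf, 2,6-lutidine, CH2Cl2, −78 → 0 °C
Reagents that add atoms: triethylsilyl trifluoromethanesulfonate, CC[Si](CC)(CC)OS(=O)(=O)C(F)(F)F
Why: Silylation of the tertiary alcohol by the silyl triflate/lutidine protocol masks the C9 oxygen before the ring is opened, so that it can neither close onto the ketone of 4 nor be lost by retro-aldol cleavage, and it places a bulky, weakly coordinating group on C9 for the later steps; no stereocentre is touched.

Step 2
Reactants: 2 triethyl{[(1S)-4-methyl-1-(propan-2-yl)cyclohex-3-en-1-yl]oxy}silane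
Product: 5 (5R)-2-methyl-5-(propan-2-yl)-5-[(triethylsilyl)oxy]cyclopent-1-ene-1-carbaldehyde, via ozonide 3 (not isolated), via keto aldehyde 4 (not isolated)
Conditions: O3, CH2Cl2, −78 °C; PPh3, −78 → 23 °C; then piperidine, AcOH (30 mol % each), toluene, 60 °C
Reagents that add atoms: ozone, O=[O+][O-]
Why: Criegee ozonolysis of the only alkene gives keto aldehyde 4, and enamine-mediated intramolecular aldol condensation (the aldehyde is the nucleophile through its piperidine enamine, the methyl ketone the electrophile, 5-enolexo closure) gives the tetrasubstituted enal C1(=O)–C10=C6, whereas hydroxide would make the ketone the nucleophile; acid-assisted loss of the new tertiary hydroxyl should be faster than loss of the silyloxy group, and C9 is not enolisable and keeps its configuration.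

Step 3
Reactants: 5 (5R)-2-methyl-5-(propan-2-yl)-5-[(triethylsilyl)oxy]cyclopent-1-ene-1-carbaldehyde; 6 (2-methylprop-2-en-1-yl)magnesium chloride
Product: 9 (1S)-3-methyl-1-{(5R)-2-methyl-5-(propan-2-yl)-5-[(triethylsilyl)oxy]cyclopent-1-en-1-yl}but-3-en-1-ol, via B-methallyl borane 7 (not isolated), via borinate 8 (not isolated)
Conditions: (−)-Ipc2BOMe [from (+)-α-pinene], 6, Et2O, −78 → 23 °C; then 5, −78 °C; NaOH, 30% H2O2, 0 → 23 °C
Reagents that add atoms: (2-methylprop-2-en-1-yl)magnesium chloride (6), CC(=C)C[Mg]Cl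
Why: Brown asymmetric allylboration with the methallyl reagent, in which the chair Zimmerman–Traxler transition state of the (+)-α-pinene-derived borane delivers the methallyl group to the Si face of the aldehyde under reagent control and so sets C1 as S (the antipodal borane would give the C1 epimer); the enal reacts only 1,2.

Step 4
Reactants: 9 (1S)-3-methyl-1-{(5R)-2-methyl-5-(propan-2-yl)-5-[(triethylsilyl)oxy]cyclopent-1-en-1-yl}but-3-en-1-ol; 10 prop-2-en-1-yl acetate
Product: 11 triethyl({(1R)-3-methyl-2-[(1S)-3-methyl-1-(prop-2-en-1-yloxy)but-3-en-1-yl]-1-(propan-2-yl)cyclopent-2-en-1-yl}oxy)silane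
Conditions: Et2Zn (0.55 equiv), THF, 0 °C; then 10, Pd(OAc)2 (5 mol %), (2-biphenylyl)di-tert-butylphosphine (10 mol %), 23 °C
Reagents that add atoms: prop-2-en-1-yl acetate (10), CC(=O)OCC=C
Why: Palladium-catalysed allylic etherification of the zinc alkoxide (zerovalent palladium formed in situ gives the π-allyl complex, which the covalent zinc alkoxide attacks) allylates the hindered secondary alcohol without a free alkali alkoxide, so the triethylsilyl group cannot shift from the C9 oxygen to the C1 oxygen; C1 is not touched.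

Step 5
Reactants: 11 triethyl({(1R)-3-methyl-2-[(1S)-3-methyl-1-(prop-2-en-1-yloxy)but-3-en-1-yl]-1-(propan-2-yl)cyclopent-2-en-1-yl}oxy)silane
Product: 12 triethyl({(1R)-3-methyl-2-[(2S)-4-methyl-3,6-dihydro-2H-pyran-2-yl]-1-(propan-2-yl)cyclopent-2-en-1-yl}oxy)silane
Conditions: second-generation Grubbs catalyst, RuCl2(=CHPh)(PCy3)(H2IMes) (5 mol %), CH2Cl2, 40 °C
Reagents that add atoms: none
Why: Ring-closing metathesis between the monosubstituted allyl and the 1,1-disubstituted methallyl alkene closes the six-membered ether O–C1–C2–C3(CH3)=C4–C5 with the trisubstituted C3=C4 bond already in its final place, the tetrasubstituted cyclopentene alkene being inert to the catalyst.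

Step 6
Reactants: 12 triethyl({(1R)-3-methyl-2-[(2S)-4-methyl-3,6-dihydro-2H-pyran-2-yl]-1-(propan-2-yl)cyclopent-2-en-1-yl}oxy)silane
Product: 14 (1R,3aS,4R)-3a,6-dimethyl-1-(propan-2-yl)-1-[(triethylsilyl)oxy]-1,2,3,3a,4,7-hexahydroazulen-4-ol, via lithio ether 13 (not isolated)
Conditions: s-BuLi (1.3 equiv), THF, −78 → −30 °C; aq. NH4Cl
Reagents that add atoms: none
Why: Proposed new method: deprotonation of 12 at C5, the only unhindered position that is both allylic (C4=C3) and α to oxygen, gives an α-oxy allyllithium whose carbanion carbon and the cyclopentene carbon C6 are the two ends of the O–C1–C10=C6 allyl ether, so a suprafacial [2,3]-Wittig shift forms C5–C6, breaks C1–O and moves the alkene to C1=C10; the closest known reaction types are the [2,3]-Wittig ring contraction of macrocyclic bis-allylic ethers and the [1,2]- and [1,4]-Wittig rearrangements of lithiated 3,6-dihydro-2H-pyrans, but a six-membered ether with an exocyclic alkenyl partner, which grows into a carbocycle one atom larger, has no direct precedent. The seven-membered carbocycle closes through a five-centre transition state that is bridged by C2–C3=C4 and therefore has the shape of an 8-oxabicyclo[3.2.1]octa-2,6-diene (1,3-diaxial bonding across the pyran, no open-chain entropy to overcome). C6 is controlled by C1: the shift is suprafacial and only the rotamer that places C2 cis to C6 can end in a cis-cycloheptene, so (S)-C1 must deliver C5 to the cyclopentene face that carries the isopropyl group, which is the required 6S configuration. C5 is controlled by the bridge: its oxygen stays on the face from which it spanned C1 and C5, syn to C7 and anti to the C6 methyl, so the trans C5–O/C6–CH3 relation that a hydride reduction would have to fight arises automatically (5R). The step needs the [2,3] shift to beat [1,2]- and [1,4]-shifts and lithiation at C5 to beat lithiation at C1; the first is helped by low temperature and the strain-free bicyclic geometry, the second by the tertiary, crowded C1–H. C9 is a spectator, and its silyl ether lies on the face opposite to the forming bond and does not coordinate the base.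

Step 7
Reactants: 14 (1R,3aS,4R)-3a,6-dimethyl-1-(propan-2-yl)-1-[(triethylsilyl)oxy]-1,2,3,3a,4,7-hexahydroazulen-4-ol
Product: 17 (3R,3aS,4S,8R,8aS)-6,8a-dimethyl-3-(propan-2-yl)-3-[(triethylsilyl)oxy]-1,2,3,3a,4,5,8,8a-octahydroazulene-4,8-diol, via hydrosilyl ether 15 (not isolated), via cyclic siloxane 16 (not isolated)
Conditions: HMe2SiCl, Et3N, CH2Cl2, 0 °C; then Pt2[(CH2=CHSiMe2)2O]3 (zerovalent platinum, 1 mol %), toluene, 60 °C; then 30% H2O2, KHCO3, THF/MeOH, 50 °C
Reagents that add atoms: hydrogen peroxide, OO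
Why: Tamao–Ito intramolecular hydrosilylation followed by Tamao–Fleming oxidation, in which the Si–H of the C5 silyl ether can reach only C1=C10 and only with silicon on C1 (six-membered siloxane; C10 and C3 are fully substituted), so Si and H add syn from the face of the C5 oxygen, which sets H10 β (trans ring fusion, 10S) and, after oxidation with retention, the C1 hydroxyl cis to the C5 oxygen (1S), while fluoride-free peroxide spares the silyl ether.

Step 8
Reactants: 17 (3R,3aS,4S,8R,8aS)-6,8a-dimethyl-3-(propan-2-yl)-3-[(triethylsilyl)oxy]-1,2,3,3a,4,5,8,8a-octahydroazulene-4,8-diol; 18 angelic acid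
Product: 21 (3R,3aS,4S,8R,8aS)-6,8a-dimethyl-3-(propan-2-yl)-3-[(triethylsilyl)oxy]-1,2,3,3a,4,5,8,8a-octahydroazulene-4,8-diyl bis[(2Z)-2-methylbut-2-enoate], via mixed anhydride 19 (not isolated), via mono-angelate 20 (not isolated)
Conditions: 18 (6 equiv), 2,4,6-trichlorobenzoyl chloride, Et3N, toluene, 23 °C; then 17, toluene, 80 °C
Reagents that add atoms: angelic acid (18), C/C=C(/C)C(=O)O
Why: Yamaguchi-type acylation through the mixed 2,4,6-trichlorobenzoic anhydride without a nucleophilic catalyst, a protocol that transfers the angeloyl group without Z to E isomerisation; both secondary alcohols can be driven to completion with excess reagent because the tertiary oxygen is silylated, and no stereocentre is involved.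

Step 9
Reactants: 21 (3R,3aS,4S,8R,8aS)-6,8a-dimethyl-3-(propan-2-yl)-3-[(triethylsilyl)oxy]-1,2,3,3a,4,5,8,8a-octahydroazulene-4,8-diyl bis[(2Z)-2-methylbut-2-enoate]
Product: 22 (3R,3aS,4S,8R,8aS)-3-hydroxy-6,8a-dimethyl-3-(propan-2-yl)-1,2,3,3a,4,5,8,8a-octahydroazulene-4,8-diyl bis[(2Z)-2-methylbut-2-enoate]
Conditions: HF·pyridine, pyridine, THF, 0 → 23 °C
Reagents that add atoms: none
Why: Fluoride-mediated desilylation under buffered, non-basic conditions frees the tertiary alcohol and should leave the allylic and the saturated angelate and every stereocentre untouched.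

**Compound list**

1 | (1S)-4-methyl-1-(propan-2-yl)cyclohex-3-en-1-ol, (S)-(+)-terpinen-4-ol | CC1=CC[C@](O)(C(C)C)CC1 | starting material
2 | triethyl{[(1S)-4-methyl-1-(propan-2-yl)cyclohex-3-en-1-yl]oxy}silane | CC1=CC[C@](O[Si](CC)(CC)CC)(C(C)C)CC1 | intermediate
3 | (4S)-1-methyl-4-(propan-2-yl)-4-[(triethylsilyl)oxy]-7,8,9-trioxabicyclo[4.2.1]nonane (ozonide, bridgeheads of either configuration) | CC12CC[C@@](O[Si](CC)(CC)CC)(C(C)C)CC(OO1)O2 | intermediate (not isolated)
4 | (3S)-6-oxo-3-(propan-2-yl)-3-[(triethylsilyl)oxy]heptanal | O=CC[C@](O[Si](CC)(CC)CC)(C(C)C)CCC(C)=O | intermediate (not isolated)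
5 | (5R)-2-methyl-5-(propan-2-yl)-5-[(triethylsilyl)oxy]cyclopent-1-ene-1-carbaldehyde | O=CC1=C(C)CC[C@@]1(O[Si](CC)(CC)CC)C(C)C | intermediate
6 | (2-methylprop-2-en-1-yl)magnesium chloride | CC(=C)C[Mg]Cl | starting material
7 | (−)-B-(2-methylprop-2-en-1-yl)diisopinocampheylborane (both isopinocampheyl groups from (+)-α-pinene) | CC(=C)CB([C@@H]1C[C@@H]2C[C@H]([C@H]1C)C2(C)C)[C@@H]1C[C@@H]2C[C@H]([C@H]1C)C2(C)C | intermediate (not isolated)
8 | (1S)-3-methyl-1-{(5R)-2-methyl-5-(propan-2-yl)-5-[(triethylsilyl)oxy]cyclopent-1-en-1-yl}but-3-en-1-yl diisopinocampheylborinate | B(O[C@@H](CC(C)=C)C1=C(C)CC[C@@]1(O[Si](CC)(CC)CC)C(C)C)([C@@H]2C[C@@H]3C[C@H]([C@H]2C)C3(C)C)[C@@H]2C[C@@H]3C[C@H]([C@H]2C)C3(C)C | intermediate (not isolated)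
9 | (1S)-3-methyl-1-{(5R)-2-methyl-5-(propan-2-yl)-5-[(triethylsilyl)oxy]cyclopent-1-en-1-yl}but-3-en-1-ol | O[C@@H](CC(C)=C)C1=C(C)CC[C@@]1(O[Si](CC)(CC)CC)C(C)C | intermediate
10 | prop-2-en-1-yl acetate (allyl acetate) | CC(=O)OCC=C | starting material
11 | triethyl({(1R)-3-methyl-2-[(1S)-3-methyl-1-(prop-2-en-1-yloxy)but-3-en-1-yl]-1-(propan-2-yl)cyclopent-2-en-1-yl}oxy)silane | C=CCO[C@@H](CC(C)=C)C1=C(C)CC[C@@]1(O[Si](CC)(CC)CC)C(C)C | intermediate
12 | triethyl({(1R)-3-methyl-2-[(2S)-4-methyl-3,6-dihydro-2H-pyran-2-yl]-1-(propan-2-yl)cyclopent-2-en-1-yl}oxy)silane | CC1=CCO[C@@H](C1)C2=C(C)CC[C@@]2(O[Si](CC)(CC)CC)C(C)C | intermediate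
13 | 6-lithio derivative of 12 (α-oxy allyllithium at C5, configuration at the metalated carbon undefined) | CC1=CC([Li])O[C@@H](C1)C2=C(C)CC[C@@]2(O[Si](CC)(CC)CC)C(C)C | intermediate (not isolated)
14 | (1R,3aS,4R)-3a,6-dimethyl-1-(propan-2-yl)-1-[(triethylsilyl)oxy]-1,2,3,3a,4,7-hexahydroazulen-4-ol (C5 OH β, C6 CH3 α, alkenes C3=C4 and C1=C10) | O[C@@H]1C=C(C)CC=C2[C@]1(C)CC[C@@]2(O[Si](CC)(CC)CC)C(C)C | intermediate
15 | {[(1R,3aS,4R)-4-[(dimethylsilyl)oxy]-3a,6-dimethyl-1-(propan-2-yl)-1,2,3,3a,4,7-hexahydroazulen-1-yl]oxy}(triethyl)silane | C[SiH](C)O[C@@H]1C=C(C)CC=C2[C@]1(C)CC[C@@]2(O[Si](CC)(CC)CC)C(C)C | intermediate (not isolated)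
16 | cyclic siloxane: C5–O–Si(CH3)2–C1 bridge on the β face of the trans-fused hydroazulene, H10 β, C9 triethylsilyl ether | C[Si]1(C)O[C@@H]2C=C(C)C[C@H]1[C@@H]3[C@]2(C)CC[C@@]3(O[Si](CC)(CC)CC)C(C)C | intermediate (not isolated)
17 | (3R,3aS,4S,8R,8aS)-6,8a-dimethyl-3-(propan-2-yl)-3-[(triethylsilyl)oxy]-1,2,3,3a,4,5,8,8a-octahydroazulene-4,8-diol | O[C@H]1CC(C)=C[C@@H](O)[C@@]2(C)CC[C@@](O[Si](CC)(CC)CC)(C(C)C)[C@H]12 | intermediate
18 | angelic acid, (2Z)-2-methylbut-2-enoic acid | C/C=C(/C)C(=O)O | starting material
19 | (2Z)-2-methylbut-2-enoic 2,4,6-trichlorobenzoic anhydride | C/C=C(/C)C(=O)OC(=O)c1c(Cl)cc(Cl)cc1Cl | intermediate (not isolated)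
20 | (3R,3aS,4S,8R,8aS)-8-hydroxy-6,8a-dimethyl-3-(propan-2-yl)-3-[(triethylsilyl)oxy]-1,2,3,3a,4,5,8,8a-octahydroazulen-4-yl (2Z)-2-methylbut-2-enoate | C/C=C(/C)C(=O)O[C@H]1CC(C)=C[C@@H](O)[C@@]2(C)CC[C@@](O[Si](CC)(CC)CC)(C(C)C)[C@H]12 | intermediate (not isolated)
21 | (3R,3aS,4S,8R,8aS)-6,8a-dimethyl-3-(propan-2-yl)-3-[(triethylsilyl)oxy]-1,2,3,3a,4,5,8,8a-octahydroazulene-4,8-diyl bis[(2Z)-2-methylbut-2-enoate] | C/C=C(/C)C(=O)O[C@H]1CC(C)=C[C@@H](OC(=O)/C(C)=C\C)[C@@]2(C)CC[C@@](O[Si](CC)(CC)CC)(C(C)C)[C@H]12 | intermediate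
22 | (3R,3aS,4S,8R,8aS)-3-hydroxy-6,8a-dimethyl-3-(propan-2-yl)-1,2,3,3a,4,5,8,8a-octahydroazulene-4,8-diyl bis[(2Z)-2-methylbut-2-enoate] | C/C=C(/C)C(=O)O[C@H]1CC(C)=C[C@@H](OC(=O)/C(C)=C\C)[C@@]2(C)CC[C@@](O)(C(C)C)[C@H]12 | target

Total step count: 9. Longest linear sequence: 9 steps.

**Steps most likely to fail, with fallbacks**

Step 6 (a [1,2]- or [1,4]-shift of the lithiated ether with ring contraction, lithiation at C1, or no shift onto the fully substituted C6). The fallback sets out from 11 and returns at 14. The open-chain bis-allylic ether 11 would be lithiated at its O-allyl methylene (n-BuLi, THF, −78 °C) and undergo the ordinary [2,3]-Wittig rearrangement to the triene alcohol (1R)-1-[(1S,2E,3R)-1-methyl-2-(3-methylbut-3-en-1-ylidene)-3-(propan-2-yl)-3-[(triethylsilyl)oxy]cyclopentyl]prop-2-en-1-ol F1. The crowded C9 substituent on the central allyl carbon should turn the methallyl arm cis to C6. Ring-closing metathesis of F1 between its vinyl and methallyl groups (second-generation Grubbs catalyst, CH2Cl2, 40 °C) would then close the seven-membered ring to 14. In this variant C5 rests only on the exo preference of the vinyl group in an open transition state, and the C5 epimer and the alkene isomer that cannot cyclise would have to be separated.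

Step 7 (slow insertion of the hindered trisubstituted alkene, or platinum hydride isomerisation of the skipped diene). The fallback sets out from 14 and returns at 17. Untethered hydroboration with 9-borabicyclo[3.3.1]nonane (2.2 equiv, THF, 23 → 50 °C; the first equivalent is taken up by the C5 hydroxyl) would give the C1-(9-borabicyclo[3.3.1]nonan-9-yl) C5-O-(9-borabicyclo[3.3.1]nonan-9-yl) adduct of 14 F2, and NaBO3·4H2O would oxidise and hydrolyse it to 17. Selectivity against C3=C4 and the β-face approach (the α face is screened by the C6 methyl and the C9 silyloxy group) would then depend on substrate bias instead of on the tether.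

Step 8 (incomplete acylation of the neopentyl C5 alcohol, or Z to E isomerisation of the angeloyl group under forcing conditions). The fallback sets out from 17 and returns at 21. Both alcohols would be esterified with the unhindered, saturated 2-[bis(2,2,2-trifluoroethoxy)phosphoryl]propanoic acid (DCC, DMAP, CH2Cl2) to the bis{2-[bis(2,2,2-trifluoroethoxy)phosphoryl]propanoate} of 17 F3. A double Still–Gennari olefination with acetaldehyde (KN(SiMe3)2, 18-crown-6, THF, −78 °C) would then build both (Z)-2-methylbut-2-enoates on the substrate.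

Further compounds
F1 | step 6 | (1R)-1-[(1S,2E,3R)-1-methyl-2-(3-methylbut-3-en-1-ylidene)-3-(propan-2-yl)-3-[(triethylsilyl)oxy]cyclopentyl]prop-2-en-1-ol | C=C[C@@H](O)[C@@]1(C)CC[C@@](O[Si](CC)(CC)CC)(C(C)C)/C1=C/CC(C)=C
F2 | step 7 | C1-(9-borabicyclo[3.3.1]nonan-9-yl) C5-O-(9-borabicyclo[3.3.1]nonan-9-yl) adduct of 14 (boron on C1 β, H10 β) | B1(C2CCCC1CCC2)[C@H]1CC(C)=C[C@@H](OB2C3CCCC2CCC3)[C@@]2(C)CC[C@@](O[Si](CC)(CC)CC)(C(C)C)[C@H]12
F3 | step 8 | (3R,3aS,4S,8R,8aS)-6,8a-dimethyl-3-(propan-2-yl)-3-[(triethylsilyl)oxy]-1,2,3,3a,4,5,8,8a-octahydroazulene-4,8-diyl bis{2-[bis(2,2,2-trifluoroethoxy)phosphoryl]propanoate} | CC(P(=O)(OCC(F)(F)F)OCC(F)(F)F)C(=O)O[C@H]1CC(C)=C[C@@H](OC(=O)C(C)P(=O)(OCC(F)(F)F)OCC(F)(F)F)[C@@]2(C)CC[C@@](O[Si](CC)(CC)CC)(C(C)C)[C@H]12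
A1 | direct plan | (1S,2R,3R)-3-hydroxy-1-methyl-3-(propan-2-yl)cyclopentane-1,2-dicarbaldehyde | O=C[C@@]1(C)CC[C@@](O)(C(C)C)[C@@H]1C=O
A2 | direct plan | (3R,3aS,4S,8R,8aS)-8a-methyl-6-methylidene-3-(propan-2-yl)decahydroazulene-3,4,8-triol | O[C@H]1CC(=C)C[C@@H](O)[C@@]2(C)CC[C@@](O)(C(C)C)[C@H]12
A3 | direct plan | (1R,3aS,8S,8aS)-8-[(tert-butyldimethylsilyl)oxy]-1-hydroxy-3a,6-dimethyl-1-(propan-2-yl)-2,3,3a,7,8,8a-hexahydroazulen-4(1H)-one | CC(C)(C)[Si](C)(C)O[C@H]1CC(C)=CC(=O)[C@@]2(C)CC[C@@](O)(C(C)C)[C@H]12
A4 | direct plan | (3R,3aS,4S,8R,8aS)-6,8a-dimethyl-3-(propan-2-yl)-1,2,3,3a,4,5,8,8a-octahydroazulene-3,4,8-triol | O[C@H]1CC(C)=C[C@@H](O)[C@@]2(C)CC[C@@](O)(C(C)C)[C@H]12
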